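**Retrosynthetic overview**

1. Target 21 is cut at the CH2 bridge into chromene Mannich base 17 (C6–CH2NMe2) and acetylfilicinic acid 19; 19 comes from 2,4,6-trihydroxyacetophenone by geminal C-methylation.
2. The strategy rests on the chromene benzene ring (C4a, C5, C6, C7, C8, C8a; chromene numbering is used throughout). Its three oxygens have different fates (O1 on C8a in the pyran ring, 5-OH, 7-OH next to the C8 acetyl), and the benzannulation delivers them already distinct as free OH, silyl ether and ethyl ether.
3. The benzene ring is built first from 3-ethoxycyclobutenone 6 and prenyl siloxyalkyne 5 (new bonds C8a–C4a and C5–C6). The pyran ring follows by oxidative closure through the only free OH, then C8 acetylation by lithiation between O1 and OEt, de-ethylation and desilylation.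
4. Siloxyalkyne 5 comes from 4-methylpent-3-enoic acid by esterification, ynolate formation and O-silylation.
5. Ring order: benzene ring (step 3), pyran ring (step 4); the filicinic acid ring is made separately (step 9) and joined last (step 10).

Key step: step 3

Assumption: the target has no stereocentre and is drawn as one enol tautomer of the acetylfilicinic acid ring; the route delivers this tautomeric system.

**Route**

Step 1
Reactants: 1 4-methylpent-3-enoic acid
Product: 2 ethyl 4-methylpent-3-enoate
Conditions: EtI, K2CO3, DMF, 25 °C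
Reagents that add atoms: iodoethane, CCI
Why: SN2 O-alkylation of the carboxylate should give the ester without acid, which could lactonise or isomerise the β,γ-unsaturated acid.

Step 2
Reactants: 2 ethyl 4-methylpent-3-enoate
Product: 5 triisopropyl[(5-methylhex-4-en-1-yn-1-yl)oxy]silane, via dibromo enolate 3 (not isolated), via lithium ynolate 4 (not isolated)
Conditions: CH2Br2, lithium 2,2,6,6-tetramethylpiperidide, THF, −78 °C; n-BuLi, −78 → 25 °C; TIPSOTf, −78 → 0 °C
Reagents that add atoms: dibromomethane, BrCBr; triisopropylsilyl trifluoromethanesulfonate, CC(C)[Si](C(C)C)(C(C)C)OS(=O)(=O)C(F)(F)F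
Why: Kowalski ester homologation, in which LiCHBr2 adds to the ester, enolate 3 undergoes bromine–lithium exchange and 1,2-shift to ynolate 4, and the bulky silyl triflate should silylate the ynolate on oxygen instead of carbon.

Step 3
Reactants: 5 triisopropyl[(5-methylhex-4-en-1-yn-1-yl)oxy]silane; 6 3-ethoxycyclobut-2-en-1-one
Product: 11 5-ethoxy-2-(3-methylbut-2-en-1-yl)-3-[(triisopropylsilyl)oxy]phenol, via ethoxyvinylketene 7 (not isolated), via vinylcyclobutenone 8 (not isolated), via dienylketene 9 (not isolated), via cyclohexadienone 10 (not isolated)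
Conditions: PhMe, 80 → 110 °C, sealed tube, argon
Reagents that add atoms: none
Why: Proposed new method: heating should open 6 by 4π electrocyclic cleavage to ethoxyvinylketene 7, whose ketene carbon is attacked by the nucleophilic prenyl-bearing carbon of 5 in a (2+2) cycloaddition that forms the C8a–C4a and C5–C6 bonds (cyclobutenone 8); 4π opening of 8 gives dienylketene 9, which cyclises to dienone 10 and enolises to phenol 11. The closest known reaction type is the Danheiser benzannulation of alkyl- or aryl-substituted cyclobutenones with siloxyalkynes to resorcinol monosilyl ethers, which has not been shown for a 3-alkoxycyclobutenone leading to a 1,3,5-trioxygenated arene; the ethoxy donor should slow the first ring opening, hence the higher final temperature. The benzene ring is closed by thermal disrotatory 6π electrocyclisation of 9 between the ketene carbon (C8a) and the terminal CH2 (C8), followed by tautomerisation. No stereocentre is formed. The step needs regioselectivity in the ketene–alkyne addition, which the polarisation of the siloxyalkyne secures (the carbon β to oxygen bonds to the electrophilic ketene carbon, so OH and prenyl end up on adjacent carbons), and chemoselectivity for the ynol ether over the prenyl alkene, which its far higher nucleophilicity secures.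

Step 4
Reactants: 11 5-ethoxy-2-(3-methylbut-2-en-1-yl)-3-[(triisopropylsilyl)oxy]phenol
Product: 12 [(7-ethoxy-2,2-dimethyl-2H-chromen-5-yl)oxy]triisopropylsilane
Conditions: DDQ, PhH, 25 → 80 °C
Reagents that add atoms: none
Why: DDQ oxidative cyclisation of an ortho-prenylphenol (benzylic hydride abstraction to an ortho-quinone methide, then oxa-6π electrocyclisation) should close the pyran ring through the only free OH, since the other ortho oxygen is silylated.

Step 5
Reactants: 12 [(7-ethoxy-2,2-dimethyl-2H-chromen-5-yl)oxy]triisopropylsilane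
Product: 14 1-{7-ethoxy-2,2-dimethyl-5-[(triisopropylsilyl)oxy]-2H-chromen-8-yl}ethan-1-one, via aryllithium 13 (not isolated)
Conditions: n-BuLi, TMEDA, THF, −20 → 0 °C; MeC(O)N(OMe)Me, −78 → 0 °C; aq. NH4Cl
Reagents that add atoms: N-methoxy-N-methylacetamide, CC(=O)N(C)OC
Why: Directed ortho-metalation should occur at C8, the CH flanked by two coordinating ether oxygens (O1 and OEt), and not at C6 next to the shielded, poorly coordinating silyl ether; Weinreb ketone synthesis then gives the methyl ketone without over-addition.

Step 6
Reactants: 14 1-{7-ethoxy-2,2-dimethyl-5-[(triisopropylsilyl)oxy]-2H-chromen-8-yl}ethan-1-one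
Product: 15 1-{7-hydroxy-2,2-dimethyl-5-[(triisopropylsilyl)oxy]-2H-chromen-8-yl}ethan-1-one
Conditions: BCl3, CH2Cl2, −78 → −20 °C; then H2O, 0 °C
Reagents that add atoms: none
Why: Chelation-assisted ether cleavage, in which BCl3 bound to the acetyl oxygen activates the neighbouring 7-ethoxy group for dealkylation by chloride at low temperature, while the unchelated bulky silyl ether and the more hindered ring oxygen O1 should be left alone.

Step 7
Reactants: 15 1-{7-hydroxy-2,2-dimethyl-5-[(triisopropylsilyl)oxy]-2H-chromen-8-yl}ethan-1-one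
Product: 16 1-(5,7-dihydroxy-2,2-dimethyl-2H-chromen-8-yl)ethan-1-one
Conditions: TBAF, AcOH, THF, 0 °C
Reagents that add atoms: none
Why: Fluoride desilylation of an aryl silyl ether, buffered with acetic acid so that the acidic acylphloroglucinol is released as the neutral phenol.

Step 8
Reactants: 16 1-(5,7-dihydroxy-2,2-dimethyl-2H-chromen-8-yl)ethan-1-one
Product: 17 1-{6-[(dimethylamino)methyl]-5,7-dihydroxy-2,2-dimethyl-2H-chromen-8-yl}ethan-1-one
Conditions: premixed aq. CH2O and aq. Me2NH, EtOH, 0 → 25 °C
Reagents that add atoms: formaldehyde, C=O; dimethylamine, CNC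
Why: Mannich aminomethylation should take place at C6, the only free ring position, which lies between two hydroxyl groups; the excess of preformed iminium suppresses bis-arylmethane formation.

Step 9
Reactants: 18 2,4,6-trihydroxyacetophenone
Product: 19 2-acetyl-3,5-dihydroxy-4,4-dimethylcyclohexa-2,5-dien-1-one (acetylfilicinic acid)
Conditions: NaOMe, MeI, MeOH, 0 → 25 °C; then aq. HCl
Reagents that add atoms: iodomethane, CI
Why: Base-mediated dearomatising C-methylation of an acylphloroglucinol, in which two methyl groups should enter at one ring carbon and the quaternary centre then blocks rearomatisation; the amount of methyl iodide limits over-methylation.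

Step 10
Reactants: 17 1-{6-[(dimethylamino)methyl]-5,7-dihydroxy-2,2-dimethyl-2H-chromen-8-yl}ethan-1-one; 19 2-acetyl-3,5-dihydroxy-4,4-dimethylcyclohexa-2,5-dien-1-one
Product: 21 2-acetyl-6-[(8-acetyl-5,7-dihydroxy-2,2-dimethyl-2H-chromen-6-yl)methyl]-3,5-dihydroxy-4,4-dimethylcyclohexa-2,5-dien-1-one (target), via quinone methide 20 (not isolated)
Conditions: 19 (1.5 equiv), 1,4-dioxane, 80 °C
Reagents that add atoms: none
Why: Retro-Mannich loss of dimethylamine from the phenolic Mannich base should give ortho-quinone methide 20, which is trapped at its exocyclic carbon by Michael addition of the acidic C6–H of 19, present in excess as the ammonium enolate, to form the methylene bridge.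

**Compound list**

1 | 4-methylpent-3-enoic acid | CC(C)=CCC(=O)O | starting material
2 | ethyl 4-methylpent-3-enoate | CCOC(=O)CC=C(C)C | intermediate
3 | lithium 1,1-dibromo-5-methylhexa-1,4-dien-2-olate | [Li+].[O-]C(CC=C(C)C)=C(Br)Br | intermediate
4 | lithium 5-methylhex-4-en-1-yn-1-olate | [Li+].[O-]C#CCC=C(C)C | intermediate
5 | triisopropyl[(5-methylhex-4-en-1-yn-1-yl)oxy]silane | CC(C)=CCC#CO[Si](C(C)C)(C(C)C)C(C)C | intermediate
6 | 3-ethoxycyclobut-2-en-1-one | CCOC1=CC(=O)C1 | starting material
7 | 3-ethoxybuta-1,3-dien-1-one | C=C(OCC)C=C=O | intermediate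
8 | 4-(1-ethoxyethenyl)-2-(3-methylbut-2-en-1-yl)-3-[(triisopropylsilyl)oxy]cyclobut-2-en-1-one (racemic) | CCOC(=C)C1C(=O)C(CC=C(C)C)=C1O[Si](C(C)C)(C(C)C)C(C)C | intermediate
9 | (3E)-5-ethoxy-2-(3-methylbut-2-en-1-yl)-3-[(triisopropylsilyl)oxy]hexa-1,3,5-trien-1-one | O=C=C(CC=C(C)C)/C(O[Si](C(C)C)(C(C)C)C(C)C)=C\C(OCC)=C | intermediate
10 | 5-ethoxy-2-(3-methylbut-2-en-1-yl)-3-[(triisopropylsilyl)oxy]cyclohexa-2,4-dien-1-one | O=C1CC(OCC)=CC(O[Si](C(C)C)(C(C)C)C(C)C)=C1CC=C(C)C | intermediate
11 | 5-ethoxy-2-(3-methylbut-2-en-1-yl)-3-[(triisopropylsilyl)oxy]phenol | CCOc1cc(O)c(CC=C(C)C)c(O[Si](C(C)C)(C(C)C)C(C)C)c1 | intermediate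
12 | [(7-ethoxy-2,2-dimethyl-2H-chromen-5-yl)oxy]triisopropylsilane | CCOc1cc(O[Si](C(C)C)(C(C)C)C(C)C)c2C=CC(C)(C)Oc2c1 | intermediate
13 | {7-ethoxy-2,2-dimethyl-5-[(triisopropylsilyl)oxy]-2H-chromen-8-yl}lithium | CCOc1cc(O[Si](C(C)C)(C(C)C)C(C)C)c2C=CC(C)(C)Oc2c1[Li] | intermediate
14 | 1-{7-ethoxy-2,2-dimethyl-5-[(triisopropylsilyl)oxy]-2H-chromen-8-yl}ethan-1-one | CCOc1cc(O[Si](C(C)C)(C(C)C)C(C)C)c2C=CC(C)(C)Oc2c1C(C)=O | intermediate
15 | 1-{7-hydroxy-2,2-dimethyl-5-[(triisopropylsilyl)oxy]-2H-chromen-8-yl}ethan-1-one | CC(=O)c1c(O)cc(O[Si](C(C)C)(C(C)C)C(C)C)c2C=CC(C)(C)Oc12 | intermediate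
16 | 1-(5,7-dihydroxy-2,2-dimethyl-2H-chromen-8-yl)ethan-1-one | CC(=O)c1c(O)cc(O)c2C=CC(C)(C)Oc12 | intermediate
17 | 1-{6-[(dimethylamino)methyl]-5,7-dihydroxy-2,2-dimethyl-2H-chromen-8-yl}ethan-1-one | CC(=O)c1c(O)c(CN(C)C)c(O)c2C=CC(C)(C)Oc12 | intermediate
18 | 2,4,6-trihydroxyacetophenone | CC(=O)c1c(O)cc(O)cc1O | starting material
19 | 2-acetyl-3,5-dihydroxy-4,4-dimethylcyclohexa-2,5-dien-1-one (acetylfilicinic acid) | CC(=O)C1=C(O)C(C)(C)C(O)=CC1=O | intermediate
20 | 8-acetyl-7-hydroxy-2,2-dimethyl-6-methylidene-2H-chromen-5(6H)-one | C=C1C(O)=C(C(C)=O)C2=C(C=CC(C)(C)O2)C1=O | intermediate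
21 | 2-acetyl-6-[(8-acetyl-5,7-dihydroxy-2,2-dimethyl-2H-chromen-6-yl)methyl]-3,5-dihydroxy-4,4-dimethylcyclohexa-2,5-dien-1-one | CC(=O)C1=C(O)C(C)(C)C(O)=C(Cc2c(O)c3c(c(C(C)=O)c2O)OC(C)(C)C=C3)C1=O | target

**Step count**

Total steps: 10. Longest linear sequence: 9 steps (steps 1–8 and 10); step 9 is a one-step side branch.

**Steps most likely to fail**

Step 3 (key benzannulation). The vinylogous-ester cyclobutenone may resist 4π opening at temperatures the siloxyalkyne tolerates. The electron-rich vinylketene may also dimerise or acylate the product phenol before the (2+2) addition. The fallback uses known phloroglucinol chemistry and accepts a separation. It sets out from 18: condensation with 3-methylbut-2-enal in pyridine at about 120 °C (Knoevenagel condensation, then oxa-6π electrocyclisation) should give 16 together with its regioisomer 1-(5,7-dihydroxy-2,2-dimethyl-2H-chromen-6-yl)ethan-1-one F1, which is removed by chromatography. The route is rejoined at 16 and continues with step 8.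

Step 10 (methylene bridge). Amine loss may be slow, or the bridge may scramble by retro-Michael fragmentation at 80 °C into symmetric bis-chromenyl and bis-filicinyl methanes. The fallback reverses the roles of the partners so that the coupling runs at ambient temperature. It sets out from 19: Mannich reaction with premixed formaldehyde and dimethylamine in ethanol at 0 °C should give the zwitterionic 2-acetyl-6-[(dimethylamino)methyl]-3,5-dihydroxy-4,4-dimethylcyclohexa-2,5-dien-1-one F2. Stirring F2 with 16 and NaOAc in methanol at 25 °C should release 2-acetyl-3-hydroxy-4,4-dimethyl-6-methylidenecyclohex-2-ene-1,5-dione F3 by loss of dimethylamine from the enolate. F3 is attacked by C6 of 16, and the fallback comes back at 21.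

Step 6 (de-ethylation). The Lewis acid may ionise the tertiary allylic C2–O1 bond of the pyran or add HCl across C3=C4 faster than it removes the ethyl group. The fallback cleaves the ether by nucleophilic attack at the alkyl carbon under basic conditions instead of Lewis-acid activation. It sets out from 14: heating with NaSEt in DMF at about 100 °C should remove the ethyl group by SN2 attack of thiolate, with the acetyl-stabilised phenoxide as leaving group. Acidic work-up should give 15, where the route is rejoined for step 7; whether the silyl ether survives these conditions is uncertain, and its loss would give 16 directly. This fallback makes no new compound (F0).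

**Further compounds**

F1 | step 3 | 1-(5,7-dihydroxy-2,2-dimethyl-2H-chromen-6-yl)ethan-1-one | CC(=O)c1c(O)cc2OC(C)(C)C=Cc2c1O
F2 | step 10 | 2-acetyl-6-[(dimethylamino)methyl]-3,5-dihydroxy-4,4-dimethylcyclohexa-2,5-dien-1-one | CC(=O)C1=C(O)C(C)(C)C(O)=C(CN(C)C)C1=O
F3 | step 10 | 2-acetyl-3-hydroxy-4,4-dimethyl-6-methylidenecyclohex-2-ene-1,5-dione | C=C1C(=O)C(C(C)=O)=C(O)C(C)(C)C1=O
F0 | step 6 | none | none
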